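Ring A (carbocycle C1–C10) is opened at C5–C6, the bond between C6, the γ-carbon of butenolide ring B (C6–O–C12–C11=C7), and C5, the carbinol carbon next to fully substituted C4. In the key step fluoride unmasks a 2-silyloxyfuran (latent ring B) whose C6 adds to the non-enolisable C5 aldehyde: one operation closes the ten-membered ring, restores the butenolide and sets C5 and C6. The precursor is an open-chain 2-silyloxyfuran aldehyde that already holds the Z-C1=C10 alkene, the 2,3-epoxide, the C9 and C14 esters and 4-methoxybenzyl ethers at O4, O8 and O13.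

Key step: step 27

Remarks on the chemistry
- Germacrane numbering is used for all intermediates (C13 on C11, C14 on C10, C15 on C4). PMB = 4-methoxybenzyl, TES = triethylsilyl, TBS = tert-butyldimethylsilyl, TBDPS = tert-butyldiphenylsilyl.
- Assumption: the (S,S)-configured ligand in step 1 is taken to give the (R)-ether 2; should the sense of induction be the opposite, its enantiomer is used.
- O13 and O8 are PMB ethers at the ring closure, because a free furanolate with an acyloxymethyl group on C11 would expel carboxylate, and a C8 acetate could migrate to the C5 alkoxide. Both acetates are put on together afterwards.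
- O4 is a PMB ether (it comes from step 1, cannot migrate to O5 and is cleaved under neutral conditions).
- The C5 aldehyde is made before the silyloxyfuran, which would not survive an oxidant.
- C8 comes from diethyl L-tartrate; the second tartrate centre (C7) is sacrificed when ring B is formed.

Step 1
Reactants: 1 isoprene monoxide
Product: 2 (R)-2-[(4-methoxybenzyl)oxy]-2-methylbut-3-en-1-ol
Conditions: Pd2(dba)3·CHCl3 (1 mol%), (S,S)-DACH-phenyl Trost ligand (3 mol%), Et3B (1 mol%), 4-methoxybenzyl alcohol, CH2Cl2, rt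
Reagents that add atoms: 4-methoxybenzyl alcohol COc1ccc(CO)cc1
Why: Dynamic kinetic asymmetric allylic etherification (Tsuji–Trost type), in which zerovalent palladium opens racemic 1 to interconverting π-allyl complexes and the boron-bound alkoxide is delivered to the tertiary terminus inside the chiral ligand pocket, which sets C4.

Step 2
Reactants: 2 (R)-2-[(4-methoxybenzyl)oxy]-2-methylbut-3-en-1-ol
Product: 3 TBDPS ether of 2
Conditions: TBDPSCl, imidazole, DMF, rt
Reagents that add atoms: tert-butyl(chloro)diphenylsilane CC(C)(C)[Si](Cl)(c1ccccc1)c1ccccc1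
Why: Imidazole-mediated silylation of the primary alcohol gives an O5 ether that outlasts the later TES cleavage and is removed by buffered fluoride.

Step 3
Reactants: 3 TBDPS ether of 2
Product: 5 (S)-3-[(tert-butyldiphenylsilyl)oxy]-2-[(4-methoxybenzyl)oxy]-2-methylpropanal, via ozonide 4 (not isolated)
Conditions: O3, CH2Cl2, −78 °C (indicator dye end-point); PPh3, −78 °C → rt
Reagents that add atoms: ozone [O-][O+]=O
Why: Ozonolysis with reductive work-up cleaves the terminal alkene before the anisyl ring reacts, and the aldehyde (C3) has no α-hydrogen, so C4 cannot epimerise.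

Step 4
Reactants: 5 C3 aldehyde
Product: 6 ethyl (2E,4R)-5-[(tert-butyldiphenylsilyl)oxy]-4-[(4-methoxybenzyl)oxy]-4-methylpent-2-enoate
Conditions: Ph3P=CHCO2Et, toluene, 60 °C
Reagents that add atoms: ethyl (triphenylphosphoranylidene)acetate CCOC(=O)C=P(c1ccccc1)(c1ccccc1)c1ccccc1
Why: Wittig olefination with a stabilised ylide adds C2 and C1 and gives the (E)-enoate needed for a trans-epoxide.

Step 5
Reactants: 6 (E)-enoate
Product: 7 (2E,4R)-5-[(tert-butyldiphenylsilyl)oxy]-4-[(4-methoxybenzyl)oxy]-4-methylpent-2-en-1-ol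
Conditions: iBu2AlH (2.2 equiv), CH2Cl2, −78 °C
Reagents that add atoms: none
Why: 1,2-Reduction of the enoate by the aluminium hydride at low temperature gives the allylic alcohol and leaves the ethers untouched.

Step 6
Reactants: 7 (E)-allylic alcohol
Product: 8 [(2R,3S)-3-{(2S)-1-[(tert-butyldiphenylsilyl)oxy]-2-[(4-methoxybenzyl)oxy]propan-2-yl}oxiran-2-yl]methanol
Conditions: Ti(OiPr)4, D-(−)-diethyl tartrate, t-BuOOH, 4 Å molecular sieves, CH2Cl2, −20 °C
Reagents that add atoms: tert-butyl hydroperoxide CC(C)(C)OO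
Why: Sharpless asymmetric epoxidation, in which the titanium–D-tartrate complex delivers oxygen to the alkene face that gives the trans-(2R,3S)-epoxide, reagent control overriding the C4 centre.

Step 7
Reactants: 8 epoxy alcohol
Product: 9 (2S,3S)-3-{(2S)-1-[(tert-butyldiphenylsilyl)oxy]-2-[(4-methoxybenzyl)oxy]propan-2-yl}oxirane-2-carbaldehyde
Conditions: Dess–Martin periodinane, NaHCO3, CH2Cl2, 0 °C → rt
Reagents that add atoms: none
Why: Buffered Dess–Martin oxidation gives the C1 epoxy aldehyde without epimerisation at C2 or epoxide opening.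

Step 8
Reactants: 9 epoxy aldehyde
Product: 10 methyl (2Z)-2-bromo-3-[(2R,3S)-3-{(2S)-1-[(tert-butyldiphenylsilyl)oxy]-2-[(4-methoxybenzyl)oxy]propan-2-yl}oxiran-2-yl]prop-2-enoate
Conditions: Ph3P=CHCO2Me, N-bromosuccinimide, CH2Cl2, −20 °C; then 9, 0 °C → rt
Reagents that add atoms: methyl (triphenylphosphoranylidene)acetate COC(=O)C=P(c1ccccc1)(c1ccccc1)c1ccccc1; N-bromosuccinimide O=C1CCC(=O)N1Br
Why: One-pot bromination–Wittig olefination, in which the stabilised α-bromo ylide places the ester (C14) trans and the bromine cis to C2, which fixes the later C1=C10 geometry.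

Step 9
Reactants: 10 (Z)-α-bromoenoate
Product: 11 (2Z)-2-bromo-3-[(2R,3S)-3-{(2S)-1-[(tert-butyldiphenylsilyl)oxy]-2-[(4-methoxybenzyl)oxy]propan-2-yl}oxiran-2-yl]prop-2-en-1-ol
Conditions: iBu2AlH (2.3 equiv), CH2Cl2, −78 °C
Reagents that add atoms: none
Why: 1,2-Reduction of the ester to the 2-bromoallylic alcohol (C14–OH) is faster at −78 °C than attack on the vinyl epoxide or the vinyl bromide.

Step 10
Reactants: 12 diethyl L-tartrate
Product: 13 diethyl (2R,3R)-2-hydroxy-3-[(4-methoxybenzyl)oxy]butanedioate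
Conditions: Ag2O, 4-methoxybenzyl chloride, CH2Cl2, rt
Reagents that add atoms: 4-methoxybenzyl chloride COc1ccc(CCl)cc1
Why: Ag2O-mediated Williamson monoalkylation of the C2-symmetric diol stops after the first ether because silver coordination activates only one hydroxyl of the diol.

Step 11
Reactants: 13 mono-PMB tartrate
Product: 14 ethyl (2R,3S)-3,4-dihydroxy-2-[(4-methoxybenzyl)oxy]butanoate
Conditions: BH3·SMe2 (1.05 equiv), NaBH4 (5 mol%), THF, 0 °C → rt; MeOH
Reagents that add atoms: none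
Why: Hydroxyl-directed borane reduction reduces only the ester next to the free hydroxyl through a cyclic alkoxyborane, which gives C6 as CH2OH and keeps the C9 ester.

Step 12
Reactants: 14 diol ester
Product: 15 ethyl (2R,3S)-2-[(4-methoxybenzyl)oxy]-3,4-bis[(triethylsilyl)oxy]butanoate
Conditions: TESCl (2.4 equiv), imidazole, DMF, 0 °C → rt
Reagents that add atoms: chlorotriethylsilane CC[Si](Cl)(CC)CC
Why: Silylation of both hydroxyls with TES gives non-chelating ethers at O6 and O7 that can later be cleaved beside the TBDPS ether.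

Step 13
Reactants: 15 bis-TES ester
Product: 16 (2R,3S)-2-[(4-methoxybenzyl)oxy]-3,4-bis[(triethylsilyl)oxy]butanal
Conditions: iBu2AlH (1.1 equiv), CH2Cl2, −78 °C
Reagents that add atoms: none
Why: Partial reduction of the α-alkoxy ester stops at the chelated aluminium hemiacetal at −78 °C, which gives the C9 aldehyde on work-up.

Step 14
Reactants: 11 (Z)-2-bromoallylic alcohol; 16 C9 aldehyde
Product: 19 seco-diol with free C9 and C14 hydroxyls, via dilithio alkenyl alkoxide 17 (not isolated), via bis(bromomagnesio) alkenyl alkoxide 18 (not isolated)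
Conditions: t-BuLi (3.1 equiv), Et2O, −78 °C; MgBr2·OEt2 (2.2 equiv), −78 °C; 16, CH2Cl2, −78 → −40 °C; aq. NH4Cl
Reagents that add atoms: none
Why: Bromine–lithium exchange with retention of alkene geometry and transmetalation to magnesium are followed by chelation-controlled (Cram chelate) addition to the α-PMB-oxy aldehyde, attack on the face away from the C7 chain giving the 8,9-syn (9R) carbinol and the C9–C10 bond.

Step 15
Reactants: 19 seco-diol; 20 3-methylbut-2-enoyl chloride
Product: 21 C14 3-methylbut-2-enoate with free C9 hydroxyl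
Conditions: 20 (1.05 equiv), 2,4,6-collidine, CH2Cl2, −78 → −20 °C
Reagents that add atoms: none
Why: Acylation with the acid chloride at low temperature takes the primary allylic C14 hydroxyl in preference to the hindered secondary C9 hydroxyl.

Step 16
Reactants: 22 methyl (S)-2-methylglycidate
Product: 23 potassium (S)-2-methylglycidate
Conditions: KOH (1.0 equiv), EtOH, 0 °C
Reagents that add atoms: potassium hydroxide [K+].[OH-]
Why: Saponification with one equivalent of hydroxide at 0 °C cleaves the methyl ester and leaves the epoxide and its quaternary centre untouched.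

Step 17
Reactants: 21 C14 ester C9 alcohol; 23 potassium (S)-2-methylglycidate
Product: 25 C9 (S)-2-methylglycidate C14 3-methylbut-2-enoate, via mixed 2,4,6-trichlorobenzoic anhydride 24 (not isolated)
Conditions: 23, 2,4,6-trichlorobenzoyl chloride, THF, rt; then 21, DMAP, toluene, rt
Reagents that add atoms: none
Why: Yamaguchi esterification, in which DMAP attacks the less hindered glycidoyl carbonyl of the mixed anhydride and the acylpyridinium acylates O9 without touching C9 or the glycidate centre.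

Step 18
Reactants: 25 bis-TES diester
Product: 26 C6,C7-diol
Conditions: HF·pyridine, pyridine, THF, 0 °C
Reagents that add atoms: none
Why: Buffered fluoride cleaves the primary and secondary TES ethers while the bulkier TBDPS ether, the esters and the epoxides remain.

Step 19
Reactants: 27 ethyl 2-(diethoxyphosphoryl)acrylate
Product: 28 ethyl 2-(diethoxyphosphoryl)-3-[(4-methoxybenzyl)oxy]propanoate (racemic)
Conditions: 4-methoxybenzyl alcohol, NaH (10 mol%), THF, 0 °C → rt
Reagents that add atoms: 4-methoxybenzyl alcohol COc1ccc(CO)cc1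
Why: Base-catalysed oxa-Michael addition of the alkoxide to the doubly activated alkene gives the C11–C13 unit, the adduct being favoured over the acrylate.

Step 20
Reactants: 28 phosphono ester
Product: 29 2-(diethoxyphosphoryl)-3-[(4-methoxybenzyl)oxy]propanoic acid (racemic)
Conditions: Me3SnOH, 1,2-dichloroethane, 70 °C; dilute HCl wash
Reagents that add atoms: trimethyltin hydroxide C[Sn](C)(C)O
Why: Neutral ester hydrolysis with the tin hydroxide avoids the phosphonate carbanion and with it retro-Michael loss of the PMB oxide.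

Step 21
Reactants: 26 C6,C7-diol; 29 phosphono acid
Product: 30 C6 2-(diethoxyphosphoryl)-3-[(4-methoxybenzyl)oxy]propanoate with free C7 hydroxyl
Conditions: EDC·HCl, DMAP (10 mol%), CH2Cl2, 0 °C
Reagents that add atoms: none
Why: Carbodiimide (Steglich) esterification takes the primary C6 hydroxyl in preference to the hindered secondary C7 hydroxyl.

Step 22
Reactants: 30 C6 phosphono ester
Product: 31 C7 ketone
Conditions: Dess–Martin periodinane, NaHCO3, CH2Cl2, 0 °C → rt
Reagents that add atoms: none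
Why: Dess–Martin oxidation of the sacrificial C7 carbinol gives the α-acyloxy ketone needed for ring B.

Step 23
Reactants: 31 C7 ketone
Product: 32 butenolide with ring B closed
Conditions: LiCl, iPr2NEt, MeCN, rt
Reagents that add atoms: none
Why: Intramolecular Horner–Wadsworth–Emmons reaction (Masamune–Roush conditions) forms C7=C11 in a five-membered ring, the irreversible ring closure outrunning the reversible loss of the β-alkoxide from the phosphonate anion.

Step 24
Reactants: 32 butenolide TBDPS ether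
Product: 33 butenolide C5 alcohol
Conditions: Bu4NF, AcOH (1:1), THF, rt
Reagents that add atoms: none
Why: Acetic acid-buffered fluoride cleaves the silyl ether without deprotonating the butenolide at C6 or touching esters and epoxides.

Step 25
Reactants: 33 butenolide C5 alcohol
Product: 34 butenolide C5 aldehyde
Conditions: Dess–Martin periodinane, NaHCO3, CH2Cl2, 0 °C
Reagents that add atoms: none
Why: Dess–Martin oxidation gives an aldehyde that cannot enolise because C4 is fully substituted.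

Step 26
Reactants: 34 butenolide C5 aldehyde
Product: 35 2-(tert-butyldimethylsilyloxy)furan C5 aldehyde (ring A open at C5–C6)
Conditions: TBSOTf (1.2 equiv), Et3N (3 equiv), CH2Cl2, −78 °C; cold pH 7 buffer, used crude
Reagents that add atoms: tert-butyldimethylsilyl trifluoromethanesulfonate CC(C)(C)[Si](C)(C)OS(=O)(=O)C(F)(F)F
Why: Soft enolisation (O-silylation of the lactone carbonyl and loss of a C6 proton to the amine) gives the aromatic 2-silyloxyfuran, while the aldehyde has no α-hydrogen and the epoxides tolerate the amine-buffered triflate at −78 °C.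

Step 27
Reactants: 35 2-(tert-butyldimethylsilyloxy)furan C5 aldehyde
Product: 38 C5-hydroxy C4-O-PMB macrocycle (rings A and B closed), via tetrabutylammonium furanolate 36 (not isolated), via tetrabutylammonium C5-alkoxide 37 (not isolated)
Conditions: Bu4N[Ph3SiF2] (1.05 equiv), THF (2 mM, slow addition of 35), −78 → −20 °C; AcOH, −78 °C; pH 7 buffer
Reagents that add atoms: none
Why: Proposed new method: fluoride cleaves the furan O–Si bond and the free furanolate 36 adds through C6 to the C5 aldehyde, the lost furan aromaticity being repaid by the conjugated butenolide, and the alkoxide 37 is protonated cold. The closest known reaction type is the intermolecular γ-selective vinylogous Mukaiyama aldol addition of 2-silyloxyfurans to α-oxygenated aldehydes under fluoride activation, which has not been shown for a medium carbocycle. Ring A closes in the 10-exo-trig mode (attack on the exocyclic C5=O), helped by the Z-C1=C10 alkene and the trans-2,3-epoxide, which pre-fold the chain, and by the 2 mM concentration, which suppresses oligomers. C5 is controlled by the C4 stereocentre, since attack anti to the C4–O bond with the tethered C3 on the side of the aldehyde hydrogen and the methyl group inside should give the 4,5-syn carbinol that the inverting epoxide closure requires. C6 is controlled by the open, non-chelated transition state of the naked furanolate, in which the ring oxygen and the aldehyde oxygen point away from each other, so that O5 and O6 should end up anti. The step needs γ- over α-attack (C11 is fully substituted by C13), no expulsion or migration of oxygen substituents (O13 and O8 are ethers) and no enolisation of the aldehyde (C4 carries no hydrogen).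

Step 28
Reactants: 38 C5-hydroxy macrocycle
Product: 39 C5 mesylate
Conditions: MsCl, Et3N, CH2Cl2, −40 °C
Reagents that add atoms: methanesulfonyl chloride CS(=O)(=O)Cl
Why: Sulfonylation of the only free hydroxyl through the sulfene proceeds at a temperature at which the amine does not yet deprotonate C6.

Step 29
Reactants: 39 C5 mesylate
Product: 40 C4,C8,C13-triol C5 mesylate
Conditions: DDQ (3.5 equiv), CH2Cl2, pH 7 phosphate buffer, 0 °C
Reagents that add atoms: none
Why: Oxidative cleavage of the three PMB ethers by hydride abstraction under buffered neutral conditions leaves the esters, the epoxides and the mesylate intact.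

Step 30
Reactants: 40 triol mesylate
Product: 41 C8,C13-diacetate C4-hydroxy C5-mesylate
Conditions: Ac2O, pyridine, DMAP (5 mol%), CH2Cl2, 0 °C
Reagents that add atoms: acetic anhydride CC(=O)OC(C)=O
Why: Acylation takes the primary C13 and the secondary C8 hydroxyl, whereas the tertiary C4 hydroxyl is not acetylated under these conditions.

Step 31
Reactants: 41 diacetate hydroxy mesylate
Product: 42 CNP0279449.1
Conditions: KN(SiMe3)2 (1.0 equiv, slow addition), THF, −78 → −40 °C; pH 7 buffer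
Reagents that add atoms: none
Why: Intramolecular Williamson reaction (3-exo-tet), in which the C4 alkoxide formed by fast O–H deprotonation displaces the C5 mesylate with inversion and gives the cis-4,5-epoxide.

Compound list
1 | isoprene monoxide (2-methyl-2-vinyloxirane, racemic) | CC1(C=C)CO1 | starting material
2 | (R)-2-[(4-methoxybenzyl)oxy]-2-methylbut-3-en-1-ol | C=C[C@@](C)(OCc1ccc(OC)cc1)CO | intermediate
3 | (R)-tert-butyl({2-[(4-methoxybenzyl)oxy]-2-methylbut-3-en-1-yl}oxy)diphenylsilane | C=C[C@@](C)(OCc1ccc(OC)cc1)CO[Si](c1ccccc1)(c1ccccc1)C(C)(C)C | intermediate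
4 | ozonide of 3 (3-substituted 1,2,4-trioxolane, mixture at the acetal carbon; not isolated) | C1OC(OO1)[C@@](C)(OCc1ccc(OC)cc1)CO[Si](c1ccccc1)(c1ccccc1)C(C)(C)C | intermediate
5 | (S)-3-[(tert-butyldiphenylsilyl)oxy]-2-[(4-methoxybenzyl)oxy]-2-methylpropanal (C3 aldehyde) | O=C[C@@](C)(OCc1ccc(OC)cc1)CO[Si](c1ccccc1)(c1ccccc1)C(C)(C)C | intermediate
6 | ethyl (2E,4R)-5-[(tert-butyldiphenylsilyl)oxy]-4-[(4-methoxybenzyl)oxy]-4-methylpent-2-enoate | CCOC(=O)/C=C/[C@@](C)(OCc1ccc(OC)cc1)CO[Si](c1ccccc1)(c1ccccc1)C(C)(C)C | intermediate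
7 | (2E,4R)-5-[(tert-butyldiphenylsilyl)oxy]-4-[(4-methoxybenzyl)oxy]-4-methylpent-2-en-1-ol | OC/C=C/[C@@](C)(OCc1ccc(OC)cc1)CO[Si](c1ccccc1)(c1ccccc1)C(C)(C)C | intermediate
8 | [(2R,3S)-3-{(2S)-1-[(tert-butyldiphenylsilyl)oxy]-2-[(4-methoxybenzyl)oxy]propan-2-yl}oxiran-2-yl]methanol (C1–C5 epoxy alcohol) | OC[C@H]1O[C@@H]1[C@@](C)(OCc1ccc(OC)cc1)CO[Si](c1ccccc1)(c1ccccc1)C(C)(C)C | intermediate
9 | (2S,3S)-3-{(2S)-1-[(tert-butyldiphenylsilyl)oxy]-2-[(4-methoxybenzyl)oxy]propan-2-yl}oxirane-2-carbaldehyde (C1 aldehyde) | O=C[C@H]1O[C@@H]1[C@@](C)(OCc1ccc(OC)cc1)CO[Si](c1ccccc1)(c1ccccc1)C(C)(C)C | intermediate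
10 | methyl (2Z)-2-bromo-3-[(2R,3S)-3-{(2S)-1-[(tert-butyldiphenylsilyl)oxy]-2-[(4-methoxybenzyl)oxy]propan-2-yl}oxiran-2-yl]prop-2-enoate | COC(=O)/C(Br)=C/[C@H]1O[C@@H]1[C@@](C)(OCc1ccc(OC)cc1)CO[Si](c1ccccc1)(c1ccccc1)C(C)(C)C | intermediate
11 | (2Z)-2-bromo-3-[(2R,3S)-3-{(2S)-1-[(tert-butyldiphenylsilyl)oxy]-2-[(4-methoxybenzyl)oxy]propan-2-yl}oxiran-2-yl]prop-2-en-1-ol (C10 bromide, C14 alcohol) | OC/C(Br)=C/[C@H]1O[C@@H]1[C@@](C)(OCc1ccc(OC)cc1)CO[Si](c1ccccc1)(c1ccccc1)C(C)(C)C | intermediate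
12 | diethyl L-tartrate, diethyl (2R,3R)-2,3-dihydroxybutanedioate | CCOC(=O)[C@H](O)[C@@H](O)C(=O)OCC | starting material
13 | diethyl (2R,3R)-2-hydroxy-3-[(4-methoxybenzyl)oxy]butanedioate | CCOC(=O)[C@H](O)[C@@H](OCc1ccc(OC)cc1)C(=O)OCC | intermediate
14 | ethyl (2R,3S)-3,4-dihydroxy-2-[(4-methoxybenzyl)oxy]butanoate (C9 ester, C8 ether, C7 and C6 hydroxyls) | OC[C@H](O)[C@@H](OCc1ccc(OC)cc1)C(=O)OCC | intermediate
15 | ethyl (2R,3S)-2-[(4-methoxybenzyl)oxy]-3,4-bis[(triethylsilyl)oxy]butanoate | CC[Si](CC)(CC)OC[C@H](O[Si](CC)(CC)CC)[C@@H](OCc1ccc(OC)cc1)C(=O)OCC | intermediate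
16 | (2R,3S)-2-[(4-methoxybenzyl)oxy]-3,4-bis[(triethylsilyl)oxy]butanal (C9 aldehyde) | CC[Si](CC)(CC)OC[C@H](O[Si](CC)(CC)CC)[C@@H](OCc1ccc(OC)cc1)C=O | intermediate
17 | dilithio alkenyl alkoxide from 11 (C10–Li, O14–Li; not isolated) | [Li]OC/C([Li])=C/[C@H]1O[C@@H]1[C@@](C)(OCc1ccc(OC)cc1)CO[Si](c1ccccc1)(c1ccccc1)C(C)(C)C | intermediate
18 | bis(bromomagnesio) alkenyl alkoxide from 17 (not isolated) | Br[Mg]OC/C([Mg]Br)=C/[C@H]1O[C@@H]1[C@@](C)(OCc1ccc(OC)cc1)CO[Si](c1ccccc1)(c1ccccc1)C(C)(C)C | intermediate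
19 | seco-diol: Z-C1=C10 alkene with free C9 and C14 hydroxyls, 2,3-epoxide, O4 and O8 PMB, O6 and O7 TES, O5 TBDPS; C2, C3, C4, C8, C9 configured as in 42 | CC[Si](CC)(CC)OC[C@H](O[Si](CC)(CC)CC)[C@@H](OCc1ccc(OC)cc1)[C@H](O)/C(CO)=C\[C@H]1O[C@@H]1[C@@](C)(OCc1ccc(OC)cc1)CO[Si](c1ccccc1)(c1ccccc1)C(C)(C)C | intermediate
20 | 3-methylbut-2-enoyl chloride | CC(C)=CC(Cl)=O | starting material
21 | C14 3-methylbut-2-enoate of 19 with free C9 hydroxyl | CC[Si](CC)(CC)OC[C@H](O[Si](CC)(CC)CC)[C@@H](OCc1ccc(OC)cc1)[C@H](O)/C(COC(=O)C=C(C)C)=C\[C@H]1O[C@@H]1[C@@](C)(OCc1ccc(OC)cc1)CO[Si](c1ccccc1)(c1ccccc1)C(C)(C)C | intermediate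
22 | methyl (S)-2-methylglycidate | COC(=O)[C@]1(C)CO1 | starting material
23 | potassium (S)-2-methylglycidate | [K+].[O-]C(=O)[C@]1(C)CO1 | intermediate
24 | mixed anhydride of (S)-2-methylglycidic acid and 2,4,6-trichlorobenzoic acid (not isolated) | O=C(OC(=O)[C@]1(C)CO1)c1c(Cl)cc(Cl)cc1Cl | intermediate
25 | C9 (S)-2-methylglycidate C14 3-methylbut-2-enoate; O6 and O7 TES | CC[Si](CC)(CC)OC[C@H](O[Si](CC)(CC)CC)[C@@H](OCc1ccc(OC)cc1)[C@H](OC(=O)[C@]1(C)CO1)/C(COC(=O)C=C(C)C)=C\[C@H]1O[C@@H]1[C@@](C)(OCc1ccc(OC)cc1)CO[Si](c1ccccc1)(c1ccccc1)C(C)(C)C | intermediate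
26 | C6,C7-diol of 25 | OC[C@H](O)[C@@H](OCc1ccc(OC)cc1)[C@H](OC(=O)[C@]1(C)CO1)/C(COC(=O)C=C(C)C)=C\[C@H]1O[C@@H]1[C@@](C)(OCc1ccc(OC)cc1)CO[Si](c1ccccc1)(c1ccccc1)C(C)(C)C | intermediate
27 | ethyl 2-(diethoxyphosphoryl)acrylate | CCOC(=O)C(=C)P(=O)(OCC)OCC | starting material
28 | ethyl 2-(diethoxyphosphoryl)-3-[(4-methoxybenzyl)oxy]propanoate (racemic) | CCOC(=O)C(COCc1ccc(OC)cc1)P(=O)(OCC)OCC | intermediate
29 | 2-(diethoxyphosphoryl)-3-[(4-methoxybenzyl)oxy]propanoic acid (racemic; C11, C12, C13 unit) | OC(=O)C(COCc1ccc(OC)cc1)P(=O)(OCC)OCC | intermediate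
30 | C6 ester of 26 with acid 29, free C7 hydroxyl (both epimers at C11) | CCOP(=O)(OCC)C(COCc1ccc(OC)cc1)C(=O)OC[C@H](O)[C@@H](OCc1ccc(OC)cc1)[C@H](OC(=O)[C@]1(C)CO1)/C(COC(=O)C=C(C)C)=C\[C@H]1O[C@@H]1[C@@](C)(OCc1ccc(OC)cc1)CO[Si](c1ccccc1)(c1ccccc1)C(C)(C)C | intermediate
31 | C7 ketone of 30 (both epimers at C11) | CCOP(=O)(OCC)C(COCc1ccc(OC)cc1)C(=O)OCC(=O)[C@@H](OCc1ccc(OC)cc1)[C@H](OC(=O)[C@]1(C)CO1)/C(COC(=O)C=C(C)C)=C\[C@H]1O[C@@H]1[C@@](C)(OCc1ccc(OC)cc1)CO[Si](c1ccccc1)(c1ccccc1)C(C)(C)C | intermediate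
32 | butenolide (ring B closed, C6H2): O13, O8, O4 PMB; O5 TBDPS; C9 glycidate; C14 senecioate | COc1ccc(COCC2=C([C@@H](OCc3ccc(OC)cc3)[C@H](OC(=O)[C@]3(C)CO3)/C(COC(=O)C=C(C)C)=C\[C@H]3O[C@@H]3[C@@](C)(OCc3ccc(OC)cc3)CO[Si](c3ccccc3)(c3ccccc3)C(C)(C)C)COC2=O)cc1 | intermediate
33 | butenolide C5 alcohol | COc1ccc(COCC2=C([C@@H](OCc3ccc(OC)cc3)[C@H](OC(=O)[C@]3(C)CO3)/C(COC(=O)C=C(C)C)=C\[C@H]3O[C@@H]3[C@@](C)(OCc3ccc(OC)cc3)CO)COC2=O)cc1 | intermediate
34 | butenolide C5 aldehyde | COc1ccc(COCC2=C([C@@H](OCc3ccc(OC)cc3)[C@H](OC(=O)[C@]3(C)CO3)/C(COC(=O)C=C(C)C)=C\[C@H]3O[C@@H]3[C@@](C)(OCc3ccc(OC)cc3)C=O)COC2=O)cc1 | intermediate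
35 | 2-(tert-butyldimethylsilyloxy)furan C5 aldehyde, ring A open at C5–C6 (key-step precursor) | COc1ccc(COCc2c(O[Si](C)(C)C(C)(C)C)occ2[C@@H](OCc3ccc(OC)cc3)[C@H](OC(=O)[C@]3(C)CO3)/C(COC(=O)C=C(C)C)=C\[C@H]3O[C@@H]3[C@@](C)(OCc3ccc(OC)cc3)C=O)cc1 | intermediate
36 | tetrabutylammonium furanolate from 35 (not isolated) | COc1ccc(COCc2c([O-])occ2[C@@H](OCc3ccc(OC)cc3)[C@H](OC(=O)[C@]3(C)CO3)/C(COC(=O)C=C(C)C)=C\[C@H]3O[C@@H]3[C@@](C)(OCc3ccc(OC)cc3)C=O)cc1.CCCC[N+](CCCC)(CCCC)CCCC | intermediate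
37 | tetrabutylammonium C5-alkoxide of the macrocycle (not isolated) | COc1ccc(COCC2=C3[C@@H](OCc4ccc(OC)cc4)[C@H](OC(=O)[C@]4(C)CO4)/C(COC(=O)C=C(C)C)=C\[C@H]4O[C@@H]4[C@@](C)(OCc4ccc(OC)cc4)[C@H]([O-])[C@@H]3OC2=O)cc1.CCCC[N+](CCCC)(CCCC)CCCC | intermediate
38 | C5-hydroxy C4-O-PMB macrocycle (key-step product; 4,5-syn, O5 and O6 anti; other centres as in 42) | COc1ccc(COCC2=C3[C@@H](OCc4ccc(OC)cc4)[C@H](OC(=O)[C@]4(C)CO4)/C(COC(=O)C=C(C)C)=C\[C@H]4O[C@@H]4[C@@](C)(OCc4ccc(OC)cc4)[C@H](O)[C@@H]3OC2=O)cc1 | intermediate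
39 | C5 mesylate of 38 | COc1ccc(COCC2=C3[C@@H](OCc4ccc(OC)cc4)[C@H](OC(=O)[C@]4(C)CO4)/C(COC(=O)C=C(C)C)=C\[C@H]4O[C@@H]4[C@@](C)(OCc4ccc(OC)cc4)[C@H](OS(C)(=O)=O)[C@@H]3OC2=O)cc1 | intermediate
40 | C4,C8,C13-triol C5 mesylate | OCC1=C2[C@@H](O)[C@H](OC(=O)[C@]3(C)CO3)/C(COC(=O)C=C(C)C)=C\[C@H]3O[C@@H]3[C@@](C)(O)[C@H](OS(C)(=O)=O)[C@@H]2OC1=O | intermediate
41 | C8,C13-diacetate C4-hydroxy C5-mesylate | CC(=O)OCC1=C2[C@@H](OC(C)=O)[C@H](OC(=O)[C@]3(C)CO3)/C(COC(=O)C=C(C)C)=C\[C@H]3O[C@@H]3[C@@](C)(O)[C@H](OS(C)(=O)=O)[C@@H]2OC1=O | intermediate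
42 | CNP0279449.1 | CC(=O)OCC1=C2[C@@H](OC(C)=O)[C@H](OC(=O)[C@]3(C)CO3)/C(COC(=O)C=C(C)C)=C\[C@H]3O[C@@H]3[C@@]3(C)O[C@H]3[C@@H]2OC1=O | target

Total step count: 31. Longest linear sequence: 24 steps (steps 1–9, 14, 15, 17, 18 and 21–31, from isoprene monoxide).

Steps most likely to fail

1. Step 27 (key step). The closure may suffer from poor facial selectivity at C5 or C6, from oligomerisation, or from retro-aldol equilibration of the alkoxide before the quench. The fallback closes the same bond by known chemistry, a chromium-mediated Barbier-type (Nozaki–Hiyama) cyclisation of an allylic bromide onto an aldehyde, which is an established way to ten-membered carbocycles. It sets out from 35: N-bromosuccinimide in THF at −78 °C brominates the silyloxyfuran at C6 and gives the γ-bromobutenolide C5 aldehyde F1. Slow addition of this to CrCl2 in THF at rt lets divalent chromium reduce the C6–Br bond, and the trivalent chromium dienolate adds through C6 to the aldehyde in a closed, metal-bridged transition state. Aqueous work-up gives 38, where the route is rejoined.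

2. Step 31. Deprotonation at C6 (γ to the lactone carbonyl) can compete with the alkoxide displacement and lead to β-elimination of the mesylate towards a C5=C6 alkylidene butenolide. The fallback avoids both sulfonate and base. It sets out from 38: TESOTf and 2,6-lutidine at −78 °C give the C5 triethylsilyl ether F2. DDQ in buffered CH2Cl2 removes the three PMB groups to give the C4,C8,C13-triol F3. Ac2O and pyridine give the C8,C13-diacetate F4. Acetic acid-buffered Bu4NF frees O5 to give the 4,5-diol diacetate F5. Mitsunobu cyclodehydration (PPh3, diisopropyl azodicarboxylate, THF, 0 °C) activates the secondary C5 hydroxyl and lets the tertiary C4 hydroxyl displace it with inversion, which gives 42 directly.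

3. Step 14. Chelation control may be incomplete (wrong configuration at C9), and the organolithium or the new C9 alkoxide may attack the vinyl epoxide. The fallback replaces the organolithium by a nickel-catalysed, chromium-mediated (Nozaki–Hiyama–Kishi) coupling, which tolerates esters and epoxides. It sets out from 11: acylation with 20 and 2,4,6-collidine gives the (Z)-2-bromoallyl 3-methylbut-2-enoate F6. Coupling of this with aldehyde 16 (CrCl2, NiCl2 as catalyst, a chiral sulfonamide ligand on chromium to enforce the 9R carbinol, THF, rt) gives 21 directly, where the route is rejoined.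

Further compounds
F1 | step 27 | γ-bromobutenolide C5 aldehyde (bromine on C6, both epimers) | COc1ccc(COCC2=C([C@@H](OCc3ccc(OC)cc3)[C@H](OC(=O)[C@]3(C)CO3)/C(COC(=O)C=C(C)C)=C\[C@H]3O[C@@H]3[C@@](C)(OCc3ccc(OC)cc3)C=O)C(Br)OC2=O)cc1
F2 | step 31 | C5 triethylsilyl ether of 38 | COc1ccc(COCC2=C3[C@@H](OCc4ccc(OC)cc4)[C@H](OC(=O)[C@]4(C)CO4)/C(COC(=O)C=C(C)C)=C\[C@H]4O[C@@H]4[C@@](C)(OCc4ccc(OC)cc4)[C@H](O[Si](CC)(CC)CC)[C@@H]3OC2=O)cc1
F3 | step 31 | C4,C8,C13-triol C5 triethylsilyl ether | OCC1=C2[C@@H](O)[C@H](OC(=O)[C@]3(C)CO3)/C(COC(=O)C=C(C)C)=C\[C@H]3O[C@@H]3[C@@](C)(O)[C@H](O[Si](CC)(CC)CC)[C@@H]2OC1=O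
F4 | step 31 | C8,C13-diacetate C4-hydroxy C5 triethylsilyl ether | CC(=O)OCC1=C2[C@@H](OC(C)=O)[C@H](OC(=O)[C@]3(C)CO3)/C(COC(=O)C=C(C)C)=C\[C@H]3O[C@@H]3[C@@](C)(O)[C@H](O[Si](CC)(CC)CC)[C@@H]2OC1=O
F5 | step 31 | C8,C13-diacetate 4,5-diol | CC(=O)OCC1=C2[C@@H](OC(C)=O)[C@H](OC(=O)[C@]3(C)CO3)/C(COC(=O)C=C(C)C)=C\[C@H]3O[C@@H]3[C@@](C)(O)[C@H](O)[C@@H]2OC1=O
F6 | step 14 | (Z)-2-bromoallyl 3-methylbut-2-enoate derived from 11 | CC(C)=CC(=O)OC/C(Br)=C/[C@H]1O[C@@H]1[C@@](C)(OCc1ccc(OC)cc1)CO[Si](c1ccccc1)(c1ccccc1)C(C)(C)C
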